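In the autumn run the reagent was the limiting reagent: 11.7 mM against 13 mM of substrate. I kept its books on the substrate scale, so the charge stood at 90.0%. Each unit of reagent stood as reagent, target or over-reaction product. The catalyst could hold 1.00% on this scale, so I dropped that entry.

| flask | substrate | reagent | free catalyst | temperature | remark | time |
|---|---|---|---|---|---|---|
| autumn | 13 mM | 11.7 mM | 0.13 mM | 20 °C | run made earlier |  |
| noon | 13 mM | 5.8 mM | 0.13 mM | 31 °C | run made earlier |  |
| summer | 13 mM | 8.8 mM | 0.13 mM | 20 °C | run made earlier |  |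
| dawn | 13 mM | 11.7 mM | 0.26 mM | 31 °C | run made earlier |  |
| Sunday's | 13 mM | 11.7 mM | 0.13 mM |  | everything together at the start at 5 °C, warmed to 25 °C at 2.5 d | 3.0 d |
| Wednesday's | 13 mM | 11.7 mM (fed, over 2.5 d) | 0.13 mM | 25 °C | all else is in the flask from the start; the feed brings no volume worth counting | 3.0 d |
| Friday's | 13 mM (fed, over 2.5 d) | 11.7 mM | 0.13 mM |  | the addition at 5 °C, then warmed to 25 °C; the feed brings no volume worth counting | 3.0 d |
| Monday's | 13 mM | 11.7 mM | 0.13 mM | 25 °C | everything together at the start | 3.0 d |

- autumn (time / d: over-reaction product / %, target / %): 0.167: 0.4, 7.8; 0.500: 4.0, 16.0; 0.833: 7.9, 20.4; 1.25: 14.2, 22.5; 1.67: 21.6, 23.7; 2.50: 35.9, 22.6; 3.00: 43.3, 20.5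
- noon (time / d: over-reaction product / %, target / %): 0.333: 5.4, 6.9; 0.625: 11.8, 7.4; 1.04: 21.1, 6.1; 1.25: 24.5, 5.3; 1.67: 30.1, 4.1; 2.08: 34.1, 2.6; 2.50: 36.9, 2.4
- summer (time / d: over-reaction product / %, target / %): 0.333: 1.5, 9.8; 0.625: 3.5, 13.3; 1.04: 9.0, 17.0; 1.25: 11.0, 17.6; 1.67: 16.6, 18.7; 2.08: 22.2, 17.7; 2.50: 27.3, 16.8
- dawn (time / d: over-reaction product / %, target / %): 0.208: 8.1, 17.1; 0.333: 15.1, 19.6; 0.625: 31.9, 19.4; 1.25: 59.9, 11.1; 2.50: 82.9, 2.1

(readings scatter by 0.3 percentage points)

- a species is counted by the substrate in it: one resting dimer counts as two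
- amounts and yields of target count idle complex too
- the numbers in the tables scatter by 0.3 percentage points (one standard deviation)
- steps thought possible: substrate + free catalyst -> catalyst intermediate A; reagent + catalyst intermediate A -> catalyst intermediate B; catalyst intermediate B -> free catalyst + target; 2 catalyst intermediate A <-> resting dimer; target -> over-reaction product; free catalyst + target <-> idle complex

- which flask leads in amount of over-reaction product, in percent of the substrate charged ("all alike" within 1.5 percentage points) (Sunday's / Wednesday's / Friday's / Monday's / all alike)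
- how much over-reaction product is there at the end, in percent of the substrate charged: Sunday's
- how much over-reaction product is there at the end, in percent of the substrate charged: Wednesday's
- how much over-reaction product is there at the end, in percent of the substrate charged: Friday's
- how much over-reaction product is there at the end, in percent of the substrate charged: Monday's

The last autumn reading gave product 43.3% and target 20.5%, so reagent stood at 26.2%. Reading reagent as first order, with constant a, I took a from the last reading of the autumn and noon runs:

a at 20 °C = 0.411 d⁻¹; a at 31 °C = 0.851 d⁻¹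

Product gains k times target per day, with k the over-reaction constant. I divided its slope around each target peak by that peak:

k at 20 °C = 0.732 d⁻¹; k at 31 °C = 3.00 d⁻¹

Interpolating the logarithms to 25 °C gave:

a = 0.572 d⁻¹; k = 1.39 d⁻¹

The quantity I carried was the target half-life, ln(2)/k, the time in which target left to itself halves into product: 0.498 d.

For Monday's I closed the books at 3.0 d:

spent 73.8%; target 10.3%; product 63.5%

Monday's stood warm for 6.02 half-lives and Sunday's for 1.00, so I expected Monday's to pass Sunday's. Wednesday's also stood 3.0 d at 25 °C, so this count did not part it from Monday's.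

The forecast said Monday's: Sunday's 22%, Wednesday's 37%, Friday's 20.5%, Monday's 64%. Its ground was “Over-reaction of target is first order”.

The flasks gave Sunday's 18.8%, Wednesday's 37.1%, Friday's 18.0% and Monday's 64.2%, so Monday's led.

    substrate + free catalyst → catalyst intermediate A (k = 1.76 M⁻¹ s⁻¹, Ea = 54.0 kJ mol⁻¹)
    reagent + catalyst intermediate A → catalyst intermediate B (k = 0.295 M⁻¹ s⁻¹, Ea = 55.0 kJ mol⁻¹)
    catalyst intermediate B → free catalyst + target (k = 0.00391 s⁻¹, Ea = 92.0 kJ mol⁻¹)
    2 catalyst intermediate A ⇌ resting dimer (K = 1.00 × 10⁵ M⁻¹, k = 3.05 M⁻¹ s⁻¹, Ea = 42.0 kJ mol⁻¹, ΔH = 25.0 kJ mol⁻¹)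
    target → over-reaction product (k = 1.61 × 10⁻⁵ s⁻¹, Ea = 94.0 kJ mol⁻¹)
    free catalyst + target ⇌ idle complex, settled at all times (K = 46.0 M⁻¹, ΔH = −75.0 kJ mol⁻¹)
    (constants at 25 °C)

The neighbour was Monday's flask read at 5.0 d, 2.00 d later, which is 4.02 half-lives. Target fell from 10.1% to 3.46%, a mean of 6.76%. With the half-life, I reckoned the gain in product as ln(2)/half-life times mean target times time, which came to 19 percentage points. The neighbour held 81.6% of over-reaction product, a gain of 17 points on Monday's.

(Readings and results are calculated from invented constants; noise was put on by code.)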